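**Strategy.** Everything rests on cutting the bond between the exocyclic ylidene carbon C1' (on C5 of the furanone ring) and the methyl-bearing stereocentre C2'. The enol-lactone unit O1–C5=C1'H of the tetronic acid ring is the anti-addition product of a carboxylate to an alkyne, so C1' is introduced as an alkynyl nucleophile: rhodium-catalysed asymmetric conjugate addition of (triisopropylsilyl)acetylene to (E)-crotonaldehyde forms C1'–C2', sets the only stereocentre and leaves an aldehyde at C4' for the E,E-diene. The precursors of this step are two small achiral molecules. The bis-furan arrives as an alkenyl iodide, and the furanone ring is closed last from an ethyl ynone and CO2.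

Key step: step 6

Assumption: (R)-DTBM-SEGPHOS is taken to deliver the alkynyl group to the enal face that gives the (S)-aldehyde; if the sense proves opposite, the (S)-ligand is used with nothing else changed.

Step 1
Reactants: 1 3-bromofuran; 2 4-bromofuran-2-carbaldehyde
Product: 4 rac-(4-bromofuran-2-yl)(furan-3-yl)methanol, via furan-3-yllithium 3 (not isolated)
Conditions: n-BuLi, THF, −78 °C; then 2, −78 °C; H2O
Reagents that add atoms: none
Why: Bromine–lithium exchange on 1 is fast at −78 °C and the furan-3-yllithium adds to the aldehyde of 2 (1,2-addition of an organolithium) much faster than it exchanges with the ring bromide of 2; the carbinol centre is racemic and is deleted in step 2.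

Step 2
Reactants: 4 rac-(4-bromofuran-2-yl)(furan-3-yl)methanol
Product: 5 4-bromo-2-(furan-3-ylmethyl)furan
Conditions: Et3SiH, CF3CO2H, CH2Cl2, 0 °C
Reagents that add atoms: none
Why: Ionic hydrogenation: the acid ionises the carbinol to a cation stabilised by both furan rings and the silane delivers hydride to it, while the C–Br bond and the ring positions should be inert at 0 °C with short contact.

Step 3
Reactants: 6 pent-3-yn-1-ol
Product: 7 5-iodopent-2-yne
Conditions: I2, PPh3, imidazole, CH2Cl2, 0 °C → rt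
Reagents that add atoms: iodine, II
Why: Appel reaction: the alkoxyphosphonium ion of the primary alcohol is displaced by iodide in an SN2 step and the internal alkyne does not react.

Step 4
Reactants: 7 5-iodopent-2-yne; 5 4-bromo-2-(furan-3-ylmethyl)furan
Product: 9 2-(furan-3-ylmethyl)-4-(pent-3-yn-1-yl)furan, via pent-3-yn-1-ylzinc iodide 8 (not isolated)
Conditions: Zn dust, LiCl, THF, 40 °C; then 5, Pd(OAc)2 (2 mol %), SPhos (4 mol %), THF, 50 °C
Reagents that add atoms: none
Why: LiCl-assisted insertion of zinc into the primary C–I bond gives an alkylzinc iodide that undergoes Negishi sp3–sp2 cross-coupling with the bromofuran on zerovalent palladium (formed in situ from Pd(OAc)2), the bulky biarylphosphine making reductive elimination faster than β-hydride elimination.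

Step 5
Reactants: 9 2-(furan-3-ylmethyl)-4-(pent-3-yn-1-yl)furan
Product: 11 (E)-2-(furan-3-ylmethyl)-4-(4-iodopent-3-en-1-yl)furan, via alkenylzirconocene chloride 10 (not isolated)
Conditions: Cp2Zr(H)Cl (2.5 equiv), THF, 50 °C; then I2, 0 °C
Reagents that add atoms: iodine, II
Why: Hydrozirconation adds Zr–H syn across the alkyne and, with excess hydride at 50 °C, should equilibrate the tetravalent zirconium onto the less hindered methyl-bearing carbon, so that iodinolysis with retention gives the (E)-2-iodoalk-2-ene that carries the trisubstituted alkene geometry.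

Step 6
Reactants: 12 (E)-but-2-enal (crotonaldehyde); 13 ethynyltri(propan-2-yl)silane ((triisopropylsilyl)acetylene)
Product: 14 (S)-3-methyl-5-(triisopropylsilyl)pent-4-ynal
Conditions: [Rh(OAc)(C2H4)2]2 (2.5 mol %), (R)-DTBM-SEGPHOS (6 mol %), MeOH, 40 °C
Reagents that add atoms: none
Why: The acetate-bridged monovalent rhodium precursor, the bisphosphine and the alkyne give an alkynylrhodium complex that inserts the C=C bond of the (E)-enal in a 1,4-sense to an oxa-π-allylrhodium, which methanol protonates to release the aldehyde and a rhodium methoxide that metalates the next alkyne. The closest known reaction type is the rhodium/bisphosphine-catalysed asymmetric conjugate alkynylation of enals and enones with bulky silylacetylenes. No ring is closed. The new C2' stereocentre (S) is controlled by the C2-symmetric ligand, whose 3,5-di-tert-butyl-4-methoxyphenyl groups leave only one π-face of the rhodium-bound enal open to alkynyl migration. The step needs 1,4- rather than 1,2-addition and enal insertion rather than alkyne dimerisation, which the soft alkynyl–rhodium bond and, respectively, the triisopropylsilyl group together with the bulky ligand secure. The silylalkyne is the latent exocyclic C5=C1' unit of the furanone ring and the aldehyde carbon is the future diene carbon C4'.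

Step 7
Reactants: 14 (S)-3-methyl-5-(triisopropylsilyl)pent-4-ynal
Product: 15 (S,E)-triisopropyl[3-methyl-6-(4,4,5,5-tetramethyl-1,3,2-dioxaborolan-2-yl)hex-5-en-1-yn-1-yl]silane
Conditions: Cl2CHBpin (2 equiv), CrCl2 (8 equiv), LiI (4 equiv), THF, 25 °C
Reagents that add atoms: 2-(dichloromethyl)-4,4,5,5-tetramethyl-1,3,2-dioxaborolane, ClC(Cl)B1OC(C)(C)C(C)(C)O1
Why: Takai–Utimoto boryl-olefination: divalent chromium turns the dihalomethylboronate into a geminal dichromium species that adds to the aldehyde and eliminates to the (E)-alkenylboronate, the stereocentre being β to the carbonyl and therefore not epimerisable.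

Step 8
Reactants: 15 (S,E)-alkenylboronate; 11 (E)-2-(furan-3-ylmethyl)-4-(4-iodopent-3-en-1-yl)furan
Product: 16 triisopropyl{(3S,5E,7E)-10-[5-(furan-3-ylmethyl)furan-3-yl]-3,7-dimethyldeca-5,7-dien-1-yn-1-yl}silane
Conditions: Pd(dppf)Cl2 (5 mol %), K3PO4, THF/H2O, 45 °C
Reagents that add atoms: none
Why: Suzuki–Miyaura coupling on zerovalent palladium (from Pd(dppf)Cl2) joins the two alkenyl partners with retention of both double-bond geometries, giving the (5E,7E)-diene without touching the silylalkyne.

Step 9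
Reactants: 16 silylalkyne diene
Product: 17 2-(furan-3-ylmethyl)-4-[(3E,5E,8S)-4,8-dimethyldeca-3,5-dien-9-yn-1-yl]furan
Conditions: TBAF, wet THF, 0 °C → rt
Reagents that add atoms: none
Why: Fluoride-induced protodesilylation of the alkynylsilane, under which the skipped enyne and the propargylic stereocentre should not be deprotonated.

Step 10
Reactants: 17 terminal alkyne
Product: 19 (6S,8E,10E)-13-[5-(furan-3-ylmethyl)furan-3-yl]-6,10-dimethyltrideca-8,10-dien-4-yn-3-one, via lithium acetylide 18 (not isolated)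
Conditions: n-BuLi (1.05 equiv), THF, −78 °C; EtC(O)N(OMe)Me, −78 → 0 °C; cold 0.5 M HCl
Reagents that add atoms: N-methoxy-N-methylpropanamide, CCC(=O)N(C)OC
Why: Weinreb ketone synthesis: the terminal alkyne is by far the most acidic site and its lithium acetylide adds only once to the N-methoxy-N-methylamide because the chelated tetrahedral adduct survives until the cold acidic quench, which also protonates the released amine so that it cannot add to the ynone.

Step 11
Reactants: 19 ethyl ynone
Product: 21 (5Z)-5-{(2S,4E,6E)-9-[5-(furan-3-ylmethyl)furan-3-yl]-2,6-dimethylnona-4,6-dien-1-ylidene}-4-hydroxy-3-methylfuran-2(5H)-one, via β-ketocarboxylate 20 (not isolated)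
Conditions: AgOAc (10 mol %), DBU (2 equiv), CO2 (1 MPa), MeCN, 25 °C; then 1 M HCl
Reagents that add atoms: carbon dioxide, O=C=O
Why: Silver-catalysed CO2 incorporation into a conjugated ynone: the amidine base and CO2 carboxylate the ethyl ketone at its α-carbon, the carboxylate oxygen closes 5-exo-dig onto the alkyne activated by monovalent silver and anti to it, and protodeargentation followed by enolisation of the furan-2,4-dione should give the (Z)-ylidene tetronic acid with C2' untouched.

**Compound list**

1 | 3-bromofuran | Brc1ccoc1 | starting material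
2 | 4-bromofuran-2-carbaldehyde | O=Cc1cc(Br)co1 | starting material
3 | furan-3-yllithium | [Li]c1ccoc1 | intermediate
4 | rac-(4-bromofuran-2-yl)(furan-3-yl)methanol | OC(c1cc(Br)co1)c1ccoc1 | intermediate
5 | 4-bromo-2-(furan-3-ylmethyl)furan | Brc1coc(Cc2ccoc2)c1 | intermediate
6 | pent-3-yn-1-ol | CC#CCCO | starting material
7 | 5-iodopent-2-yne | CC#CCCI | intermediate
8 | pent-3-yn-1-ylzinc iodide | CC#CCC[Zn]I | intermediate
9 | 2-(furan-3-ylmethyl)-4-(pent-3-yn-1-yl)furan | CC#CCCc1coc(Cc2ccoc2)c1 | intermediate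
10 | chlorobis(cyclopentadienyl){(E)-5-[5-(furan-3-ylmethyl)furan-3-yl]pent-2-en-2-yl}zirconium | C/C(=C\CCc1coc(Cc2ccoc2)c1)[Zr](Cl)(C1C=CC=C1)C1C=CC=C1 | intermediate
11 | (E)-2-(furan-3-ylmethyl)-4-(4-iodopent-3-en-1-yl)furan | C/C(I)=C\CCc1coc(Cc2ccoc2)c1 | intermediate
12 | (E)-but-2-enal | C/C=C/C=O | starting material
13 | ethynyltri(propan-2-yl)silane | C#C[Si](C(C)C)(C(C)C)C(C)C | starting material
14 | (S)-3-methyl-5-(triisopropylsilyl)pent-4-ynal | CC(C)[Si](C#C[C@@H](C)CC=O)(C(C)C)C(C)C | intermediate
15 | (S,E)-triisopropyl[3-methyl-6-(4,4,5,5-tetramethyl-1,3,2-dioxaborolan-2-yl)hex-5-en-1-yn-1-yl]silane | CC(C)[Si](C#C[C@@H](C)C/C=C/B1OC(C)(C)C(C)(C)O1)(C(C)C)C(C)C | intermediate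
16 | triisopropyl{(3S,5E,7E)-10-[5-(furan-3-ylmethyl)furan-3-yl]-3,7-dimethyldeca-5,7-dien-1-yn-1-yl}silane | CC(C)[Si](C#C[C@@H](C)C/C=C/C(C)=C/CCc1coc(Cc2ccoc2)c1)(C(C)C)C(C)C | intermediate
17 | 2-(furan-3-ylmethyl)-4-[(3E,5E,8S)-4,8-dimethyldeca-3,5-dien-9-yn-1-yl]furan | C#C[C@@H](C)C/C=C/C(C)=C/CCc1coc(Cc2ccoc2)c1 | intermediate
18 | lithium acetylide of 17 | [Li]C#C[C@@H](C)C/C=C/C(C)=C/CCc1coc(Cc2ccoc2)c1 | intermediate
19 | (6S,8E,10E)-13-[5-(furan-3-ylmethyl)furan-3-yl]-6,10-dimethyltrideca-8,10-dien-4-yn-3-one | CCC(=O)C#C[C@@H](C)C/C=C/C(C)=C/CCc1coc(Cc2ccoc2)c1 | intermediate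
20 | (6S,8E,10E)-13-[5-(furan-3-ylmethyl)furan-3-yl]-2,6,10-trimethyl-3-oxotrideca-8,10-dien-4-ynoic acid (present as its amidinium carboxylate, C2 unassigned) | OC(=O)C(C)C(=O)C#C[C@@H](C)C/C=C/C(C)=C/CCc1coc(Cc2ccoc2)c1 | intermediate
21 | (5Z)-5-{(2S,4E,6E)-9-[5-(furan-3-ylmethyl)furan-3-yl]-2,6-dimethylnona-4,6-dien-1-ylidene}-4-hydroxy-3-methylfuran-2(5H)-one | CC1=C(O)/C(=C/[C@@H](C)C/C=C/C(C)=C/CCc2coc(Cc3ccoc3)c2)OC1=O | target

**Step count.** Total: 11 steps. Longest linear sequence: 8 steps (1, 2, 4, 5, 8, 9, 10, 11).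

**Steps most likely to fail**

Step 11. Proton transfer at the propargylic C2' position of the ynone under the amidine base (ynone–allenone isomerisation) would erode the configuration, and the carboxylate could close in the 6-endo sense. The fallback closes the ring without base on a substrate whose C4 is still sp3; it sets out from 17 and returns at 21. The lithium acetylide 18 is formylated with DMF to give (4S,6E,8E)-11-[5-(furan-3-ylmethyl)furan-3-yl]-4,8-dimethylundeca-6,8-dien-2-ynal F1. The dianion of propanoic acid (2 LiN(i-Pr)2, THF, −78 °C) adds to this aldehyde in an aldol addition to give (6S,8E,10E)-13-[5-(furan-3-ylmethyl)furan-3-yl]-3-hydroxy-2,6,10-trimethyltrideca-8,10-dien-4-ynoic acid F2 as a diastereomer mixture. AgNO3-catalysed 5-exo-dig cycloisomerisation of this γ,δ-alkynoic acid gives (5Z)-5-{(2S,4E,6E)-9-[5-(furan-3-ylmethyl)furan-3-yl]-2,6-dimethylnona-4,6-dien-1-ylidene}-4-hydroxy-3-methyloxolan-2-one F3. Dess–Martin oxidation of the C4 carbinol gives the furan-2,4-dione, which is 21 in its enol form.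

Step 6. Facial discrimination at rhodium may be insufficient for the small β-methyl group, and the alkyne may be lost through dimerisation before conjugate addition. The fallback makes the same C1'–C2' bond by copper-catalysed SN2′ allylic substitution; it sets out from 13 and returns at 14. (E)-But-2-en-1-ol is phosphorylated (ClP(O)(OEt)2, pyridine) to (E)-but-2-en-1-yl diethyl phosphate F4. Compound 13 is aluminated (i-Bu2AlH, Et3N cat.) to diisobutyl[(triisopropylsilyl)ethynyl]aluminium F5. Enantioselective allylic substitution of F4 by F5 with CuCl2·2H2O and a chiral sulfonate-bearing N-heterocyclic carbene ligand gives the branched enyne (S)-triisopropyl(3-methylpent-4-en-1-yn-1-yl)silane F6. 9-BBN hydroboration of the vinyl group and NaOH/H2O2 oxidation give (S)-3-methyl-5-(triisopropylsilyl)pent-4-yn-1-ol F7, and Dess–Martin oxidation returns 14.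

Step 5. Regiochemical equilibration may be incomplete, leaving zirconium distributed over both alkyne carbons and giving regioisomeric iodides that are hard to separate. The fallback sets the trisubstituted alkene with a stabilised ylide and forms the diene by Wittig olefination; it sets out from 5 and 14 and returns at 16, so that steps 3, 4, 5 and 7 are not needed. B-alkyl Suzuki–Miyaura coupling of 5 with the 9-BBN adduct of 3,3-diethoxyprop-1-ene (Pd(dppf)Cl2, K3PO4) gives 4-(3,3-diethoxypropyl)-2-(furan-3-ylmethyl)furan F8. Aqueous oxalic acid in THF frees 3-[5-(furan-3-ylmethyl)furan-3-yl]propanal F9. Wittig reaction with ethyl 2-(triphenylphosphoranylidene)propanoate gives ethyl (E)-5-[5-(furan-3-ylmethyl)furan-3-yl]-2-methylpent-2-enoate F10. i-Bu2AlH reduces it to (E)-5-[5-(furan-3-ylmethyl)furan-3-yl]-2-methylpent-2-en-1-ol F11. CBr4/PPh3 gives (E)-4-(5-bromo-4-methylpent-3-en-1-yl)-2-(furan-3-ylmethyl)furan F12. PBu3 gives tributyl{(E)-5-[5-(furan-3-ylmethyl)furan-3-yl]-2-methylpent-2-en-1-yl}phosphonium bromide F13. Its ylide (NaN(SiMe3)2, THF, −78 °C) reacts with aldehyde 14 in the E-selective Wittig olefination typical of allylic trialkylphosphonium ylides to give 16.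

**Further compounds**

F1 | step 11 | (4S,6E,8E)-11-[5-(furan-3-ylmethyl)furan-3-yl]-4,8-dimethylundeca-6,8-dien-2-ynal | O=CC#C[C@@H](C)C/C=C/C(C)=C/CCc1coc(Cc2ccoc2)c1
F2 | step 11 | (6S,8E,10E)-13-[5-(furan-3-ylmethyl)furan-3-yl]-3-hydroxy-2,6,10-trimethyltrideca-8,10-dien-4-ynoic acid | OC(=O)C(C)C(O)C#C[C@@H](C)C/C=C/C(C)=C/CCc1coc(Cc2ccoc2)c1
F3 | step 11 | (5Z)-5-{(2S,4E,6E)-9-[5-(furan-3-ylmethyl)furan-3-yl]-2,6-dimethylnona-4,6-dien-1-ylidene}-4-hydroxy-3-methyloxolan-2-one | CC1C(O)/C(=C/[C@@H](C)C/C=C/C(C)=C/CCc2coc(Cc3ccoc3)c2)OC1=O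
F4 | step 6 | (E)-but-2-en-1-yl diethyl phosphate | C/C=C/COP(=O)(OCC)OCC
F5 | step 6 | diisobutyl[(triisopropylsilyl)ethynyl]aluminium | CC(C)C[Al](CC(C)C)C#C[Si](C(C)C)(C(C)C)C(C)C
F6 | step 6 | (S)-triisopropyl(3-methylpent-4-en-1-yn-1-yl)silane | CC(C)[Si](C#C[C@@H](C)C=C)(C(C)C)C(C)C
F7 | step 6 | (S)-3-methyl-5-(triisopropylsilyl)pent-4-yn-1-ol | CC(C)[Si](C#C[C@@H](C)CCO)(C(C)C)C(C)C
F8 | step 5 | 4-(3,3-diethoxypropyl)-2-(furan-3-ylmethyl)furan | CCOC(CCc1coc(Cc2ccoc2)c1)OCC
F9 | step 5 | 3-[5-(furan-3-ylmethyl)furan-3-yl]propanal | O=CCCc1coc(Cc2ccoc2)c1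
F10 | step 5 | ethyl (E)-5-[5-(furan-3-ylmethyl)furan-3-yl]-2-methylpent-2-enoate | CCOC(=O)/C(C)=C/CCc1coc(Cc2ccoc2)c1
F11 | step 5 | (E)-5-[5-(furan-3-ylmethyl)furan-3-yl]-2-methylpent-2-en-1-ol | OC/C(C)=C/CCc1coc(Cc2ccoc2)c1
F12 | step 5 | (E)-4-(5-bromo-4-methylpent-3-en-1-yl)-2-(furan-3-ylmethyl)furan | BrC/C(C)=C/CCc1coc(Cc2ccoc2)c1
F13 | step 5 | tributyl{(E)-5-[5-(furan-3-ylmethyl)furan-3-yl]-2-methylpent-2-en-1-yl}phosphonium bromide | CCCC[P+](CCCC)(CCCC)C/C(C)=C/CCc1coc(Cc2ccoc2)c1.[Br-]
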